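**Remark on the chemistry.** The target has no stereocentre. The rings are called A (terminal dihydroxy ring), B (central ring) and C (ring with OCH3 and CO2H). Each is numbered as a benzoic acid with the carbonyl-bearing carbon as C1, so every ring has oxygen on C2 and C4 and CH3 on C6.

## Analysis of the target

The target is a tridepside: three separate benzene rings joined head to tail by two aryl ester bonds, the C1 carbonyl of ring A to O-4 of ring B and the C1 carbonyl of ring B to O-4 of ring C, with a free carboxylic acid on C1 of ring C. All three rings share the orsellinic acid pattern; rings A and B are orsellinic acid itself, whereas ring C has OCH3 on C2. There is no stereocentre, so the task is one of regiochemistry on ring C and of chemoselectivity among six oxygen functions and three carboxyl carbons. The sensitive groups are the two aryl esters, which hydroxide, alkoxides and amines cleave or scramble, the free phenols, and the electron-rich benzoic acid, which can decarboxylate when heated. Both ester carbonyls are flanked by two ortho substituents, so the ester bonds are slow to form and need strongly activated acyl donors. The real difficulty is ring C: in an orsellinate the C4 hydroxyl is the reactive one and the C2 hydroxyl is chelated to the carbonyl, yet here methyl sits on O-2 and O-4 must stay free for acylation. The strategy rests on the row C2–OCH3, C1–CO2H, C6–CH3 of ring C: the two carbon substituents stand on neighbouring carbons beside the methoxy group, which is where a nucleophile and an electrophile end up after adding across a C1–C6 aryne that has OCH3 on C2, while the C4 oxygen, meta to all three, can enter under its own protecting group.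

## Retrosynthetic reasoning

**Target 21 to 20.** The last operation should be neutral and non-nucleophilic, because the depside bonds and the free acid tolerate little else. All phenols of rings A and B and the ring C carboxyl are therefore masked as benzyl groups in 20, so one hydrogenolysis removes them together.

**20 to 10 and 18.** The ester C–O bond between the ring B carbonyl and O-4 of ring C is cut. This cut separates the one ring that cannot be bought in usable form (ring C, phenol 10) from the two rings that are orsellinic acid 11 (acid 18). It is also the most convergent division. In the forward sense acid 18 is activated as chloride 19 and acylates the only free hydroxyl of 10.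

**10 to 9 to 8.** These are protecting-group changes only. The carboxyl of 8 becomes a benzyl ester (9) so that it cannot form mixed anhydrides during the coupling, and the silyl ether is then removed to free O-4. The O-2/O-4 distinction is already present in 8 as methyl ether against silyl ether.

**8 to 2, 3 and 4 (key disconnection).** The C6–CH3 and C1–CO2H bonds of ring C are cut together. They lie on adjacent carbons next to the methoxy group, so both can come from one aryne: methyl from 3 as the nucleophile, carboxyl from 4 as the electrophile. What remains is the 1,3,5-trisubstituted arene 2, with fluorine on the carbon that will carry methyl. Cutting instead at the O–CH3 bond of an orsellinate would mean methylating the less reactive hydroxyl in the presence of the more reactive one. The forward reaction has to lithiate 2 between F and OCH3, expel fluoride, add methyl to the aryne carbon remote from OCH3 and carboxylate the carbon beside it.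

**2 to 1.** The O–Si bond is cut. The bulky silyl group is not only a protecting group: it blocks lithiation at the two ring positions beside it.

**18 to 17 to 16.** The ring B carboxyl is released from an allyl ester, which is orthogonal both to the benzyl groups and to the aryl ester. The benzyl ether on O-2 of ring B is traced back to the free chelated phenol of 16, so that the acid chloride 19 carries no free hydroxyl.

**16 to 13 and 14.** The A–B ester bond is cut. Forward, chloride 15 (from acid 13) acylates 14 at O-4, the hydroxyl that is neither chelated nor beside the ester.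

**13 and 14 to 11.** Both pieces come from orsellinic acid 11 by alkylation: exhaustive benzylation and saponification (12, then 13) for ring A, carboxylate allylation (14) for ring B.

## Alternatives that were turned down

**Alternative 1:** Ring B is cut across C1–C2 and C5–C6 into the ketene acetal diene A2, which already carries ring A as a 3-aroyloxy group, and the ring C but-2-ynoate A3. A thermal [4+2] cycloaddition followed by elimination of the methoxy group would give the tridepside A1 with O-2 of ring B free.
- For: it is the most convergent plan, since both depside bonds exist on small pieces before ring B does. The polarisation of the partners fixes the regiochemistry, the CH2 terminus of A2 attacking the methyl-bearing alkyne carbon of A3. Ring B arrives without a protecting group on O-2; on this point it is stronger than the chosen route, which spends step 9 on that oxygen.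
- Against: A2 is at once a silyl ketene acetal and an enol ester. Its preparation requires a dienolate that can attack its own aroyl group, and the acyloxy group is a weaker donor than the silyloxy group of the usual dienes of this type. A3 is a β-methyl ynoate, a sluggish dienophile, so heating is needed that A2 is unlikely to survive.
- Comparison: A3 still has to be made from the ring C phenol 10, so the O-2/O-4 problem of ring C is untouched, and the ring that is built is available as orsellinic acid 11. The step count is comparable. The chosen route instead places its one demanding step at step 2, on a small molecule, and solves the ring C pattern directly.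

**Alternative 2:** Ring A is opened at C1–C6 to a triketo ester chain, and the A–B ester bond is traced to an acylketene released from dioxinone A5 on heating and captured by the B–C phenol A6. The resulting aryl 3,5,7-trioxooctanoate A7 would be folded by base and then acid (C2 onto the C7 ketone) to give A4.
- For: the route is biomimetic and ring A appears with both hydroxyls free, so the benzylation and hindered saponification of steps 5 and 6 are not needed. The ester bond is made by ketene capture instead of by attack on a doubly ortho-substituted acyl chloride. On both points it is stronger than the chosen route.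
- Against: in A7 the ring B phenoxide is a good leaving group. Under the base needed for the aldol folding, the chain can instead close from C6 onto the ester carbonyl (Claisen mode) or through an enol oxygen to a 4-hydroxy-2-pyrone, each of which expels A6 and destroys the bond just made.
- Comparison: A6 needs everything the chosen route needs for ring C plus a ring B differentiated at O-2 and O-4, and the key step again builds a ring that orsellinic acid 11 supplies. The chosen route offers ordinary acylation chemistry for the ester bonds and keeps the risk early.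

**Alternative 3:** Ring A is cut at C2–C3, C4–C5 and C1–C2. Photochemical Wolff rearrangement of diazoketone A10, carried on the B–C didepside, would give a vinylketene that adds the silyloxyalkyne A9; 4π opening of the cyclobutenone and 6π closure would give A8.
- For: the mechanism fixes the substitution pattern of ring A, the conditions are free of base and nucleophiles, and ring A needs no protecting-group handling of its own, which is an advantage over steps 5 and 6.
- Against: A10 contains two aryl benzoate chromophores that can undergo photo-Fries rearrangement under the irradiation the Wolff step needs. Its diazo group sits beside an electron-poor alkene of the fumarate type, a good partner for dipolar cycloaddition with a second molecule. The differentiated hydroxyls of ring A in A8 are of no use, since both are free in the target.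
- Comparison: it is the longest of the four plans, places a photochemical cascade on the most advanced intermediate, and again rebuilds an orsellinate. The chosen route buys rings A and B and uses its key step on the only ring that needs it.

Key step: step 2

## Route

**Step 1**
Reactants: 1 3-fluoro-5-methoxyphenol
Product: 2 (3-fluoro-5-methoxyphenoxy)tri(propan-2-yl)silane
Conditions: i-Pr3SiCl, imidazole, DMF, rt
Reagents that add atoms: chlorotri(propan-2-yl)silane, CC(C)[Si](Cl)(C(C)C)C(C)C
Why: Imidazole-promoted silylation of a phenol (silyl ether formation) is routine; the bulky silyl group survives n-BuLi and MeMgBr and shields both ring positions beside it from lithiation.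

**Step 2**
Reactants: 2 (3-fluoro-5-methoxyphenoxy)tri(propan-2-yl)silane; 3 methylmagnesium bromide; 4 carbon dioxide
Product: 8 2-methoxy-6-methyl-4-[tri(propan-2-yl)silyloxy]benzoic acid, via the 2-lithio aryl fluoride 5 (not isolated), via the methoxyaryne 6 (not isolated), via the arylmagnesium bromide 7 (not isolated)
Conditions: n-BuLi (1.0 equiv), THF, −78 °C; MeMgBr (3 equiv), −78 °C → rt; CO2 (gas), 0 °C → rt; cold 1 M HCl
Reagents that add atoms: methylmagnesium bromide (3), C[Mg]Br; carbon dioxide (4), O=C=O
Why: n-BuLi should remove the ring proton flanked by F and OCH3, which both acidify it while OCH3 also coordinates lithium, giving 5; the two other ring protons lie beside the bulky silyloxy group. After MeMgBr is added and the mixture warms, metal fluoride is lost and aryne 6 forms slowly in the presence of a large excess of the methyl nucleophile. Carbomagnesiation should place CH3 on the aryne carbon remote from OCH3 (the former C–F carbon) and magnesium on the carbon beside OCH3, where the charge is inductively stabilised and chelated, giving 7. CO2 then carboxylates that carbon and acid work-up gives 8 with OCH3, CO2H and CH3 in a row. The closest known reaction type is the three-component aryne coupling: a 3-methoxyaryne from an ortho-lithiated fluoroanisole, Grignard addition distal to the methoxy group, and electrophilic trapping of the arylmagnesium. No ring is closed and no stereocentre is formed. The step needs site-selective lithiation, secured by the silyl bulk and the cooperative F/OCH3 activation, and regioselective addition, secured by the methoxy group next to the triple bond, which should outweigh the weak opposite bias of the remote silyloxy group; one equivalent of n-BuLi and excess MeMgBr suppress addition of butyl or of 5 to the aryne.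

**Step 3**
Reactants: 8 2-methoxy-6-methyl-4-[tri(propan-2-yl)silyloxy]benzoic acid
Product: 9 benzyl 2-methoxy-6-methyl-4-[tri(propan-2-yl)silyloxy]benzoate
Conditions: BnBr, KHCO3, DMF, rt
Reagents that add atoms: benzyl bromide, BrCc1ccccc1
Why: SN2 alkylation of the carboxylate takes place at oxygen, away from the hindered carbonyl carbon, so the two ortho substituents do not slow it; KHCO3 is too weak a base to cleave the aryl silyl ether.

**Step 4**
Reactants: 9 benzyl 2-methoxy-6-methyl-4-[tri(propan-2-yl)silyloxy]benzoate
Product: 10 benzyl 4-hydroxy-2-methoxy-6-methylbenzoate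
Conditions: Bu4NF, AcOH, THF, 0 °C
Reagents that add atoms: none
Why: Fluoride-mediated desilylation is driven by the strong Si–F bond; acetic acid buffers the phenoxide, and the benzyl ester and methyl ether are inert.

**Step 5**
Reactants: 11 orsellinic acid (2,4-dihydroxy-6-methylbenzoic acid)
Product: 12 benzyl 2,4-bis(benzyloxy)-6-methylbenzoate
Conditions: BnBr (3.5 equiv), K2CO3, DMF, 50 °C
Reagents that add atoms: benzyl bromide, BrCc1ccccc1
Why: Williamson etherification of both phenols together with carboxylate alkylation; with excess benzyl bromide in DMF the chelated O-2 is alkylated as well.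

**Step 6**
Reactants: 12 benzyl 2,4-bis(benzyloxy)-6-methylbenzoate
Product: 13 2,4-bis(benzyloxy)-6-methylbenzoic acid
Conditions: KOH, DMSO–H2O, 90 °C; then cold 1 M HCl
Reagents that add atoms: potassium hydroxide, [K+].[OH-]
Why: Saponification; poorly solvated hydroxide in hot aqueous DMSO should attack the doubly ortho-substituted ester, benzyl aryl ethers are stable to base, and cold acidification avoids decarboxylation.

**Step 7**
Reactants: 11 orsellinic acid
Product: 14 prop-2-enyl 2,4-dihydroxy-6-methylbenzoate
Conditions: allyl bromide (1.05 equiv), KHCO3, DMF, rt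
Reagents that add atoms: allyl bromide (3-bromoprop-1-ene), C=CCBr
Why: Chemoselective carboxylate alkylation: KHCO3 deprotonates only the carboxylic acid, so the allyl group goes on the carboxylate and both phenols stay free.

**Step 8**
Reactants: 13 2,4-bis(benzyloxy)-6-methylbenzoic acid; 14 prop-2-enyl 2,4-dihydroxy-6-methylbenzoate
Product: 16 prop-2-enyl 4-[2,4-bis(benzyloxy)-6-methylbenzoyl]oxy-2-hydroxy-6-methylbenzoate, via acid chloride 15 (not isolated)
Conditions: (COCl)2, DMF (cat.), CH2Cl2, 0 °C → rt, evaporate; then 14, Et3N, DMAP (cat.), CH2Cl2, 0 °C → rt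
Reagents that add atoms: none
Why: Acid chloride formation through the chloroiminium from oxalyl chloride and DMF, then DMAP-catalysed acylation of a phenol; O-4 of 14 is the more acidic and unhindered hydroxyl, whereas O-2 is hydrogen-bonded to the ester carbonyl and lies beside it, so the bulky acyl chloride should react at O-4 only.

**Step 9**
Reactants: 16 prop-2-enyl 4-[2,4-bis(benzyloxy)-6-methylbenzoyl]oxy-2-hydroxy-6-methylbenzoate
Product: 17 prop-2-enyl 2-(benzyloxy)-4-[2,4-bis(benzyloxy)-6-methylbenzoyl]oxy-6-methylbenzoate
Conditions: BnBr, K2CO3, DMF, rt → 40 °C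
Reagents that add atoms: benzyl bromide, BrCc1ccccc1
Why: Williamson ether synthesis on the chelated phenol; the aryl ester carbonyl is shielded by two ortho substituents, and the ring B phenoxide is meta to the acyloxy group, so no intramolecular acyl shift is possible.

**Step 10**
Reactants: 17 prop-2-enyl 2-(benzyloxy)-4-[2,4-bis(benzyloxy)-6-methylbenzoyl]oxy-6-methylbenzoate
Product: 18 2-(benzyloxy)-4-[2,4-bis(benzyloxy)-6-methylbenzoyl]oxy-6-methylbenzoic acid
Conditions: Pd(PPh3)4 (5 mol %), N-methylaniline, THF, rt
Reagents that add atoms: none
Why: Tsuji–Trost deallylation: zerovalent palladium ionises the allyl ester to a π-allyl complex that N-methylaniline captures; the reaction occurs at the allyl group, far from the hindered carbonyl, and touches neither the benzyl ethers nor the aryl ester.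

**Step 11**
Reactants: 18 2-(benzyloxy)-4-[2,4-bis(benzyloxy)-6-methylbenzoyl]oxy-6-methylbenzoic acid; 10 benzyl 4-hydroxy-2-methoxy-6-methylbenzoate
Product: 20 benzyl 4-[2-(benzyloxy)-4-[2,4-bis(benzyloxy)-6-methylbenzoyl]oxy-6-methylbenzoyl]oxy-2-methoxy-6-methylbenzoate, via acid chloride 19 (not isolated)
Conditions: (COCl)2, DMF (cat.), CH2Cl2, 0 °C → rt, evaporate; then 10, Et3N, DMAP (cat.), CH2Cl2, 0 °C → rt
Reagents that add atoms: none
Why: The same acid chloride formation and DMAP-catalysed phenol acylation as in step 8; 10 has a single free hydroxyl and 19 has none, so only the desired ester bond can form.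

**Step 12**
Reactants: 20 benzyl 4-[2-(benzyloxy)-4-[2,4-bis(benzyloxy)-6-methylbenzoyl]oxy-6-methylbenzoyl]oxy-2-methoxy-6-methylbenzoate
Product: 21 4-[4-(2,4-dihydroxy-6-methylbenzoyl)oxy-2-hydroxy-6-methylbenzoyl]oxy-2-methoxy-6-methylbenzoic acid (target)
Conditions: H2 (1 atm), 10% Pd/C, EtOAc–THF, rt
Reagents that add atoms: none
Why: Heterogeneous hydrogenolysis of benzylic C–O bonds should remove the three benzyl ethers and the benzyl ester at once under neutral conditions; aryl esters, the methyl ether and the arenes are not reduced, and a non-nucleophilic solvent avoids transesterification.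

## Compound list

1 | 3-fluoro-5-methoxyphenol | COc1cc(O)cc(F)c1 | starting material
2 | (3-fluoro-5-methoxyphenoxy)tri(propan-2-yl)silane | COc1cc(F)cc(O[Si](C(C)C)(C(C)C)C(C)C)c1 | intermediate
3 | methylmagnesium bromide | C[Mg]Br | starting material
4 | carbon dioxide | O=C=O | starting material
5 | [2-fluoro-6-methoxy-4-[tri(propan-2-yl)silyloxy]phenyl]lithium | COc1cc(O[Si](C(C)C)(C(C)C)C(C)C)cc(F)c1[Li] | intermediate
6 | 3-methoxy-5-[tri(propan-2-yl)silyloxy]benzyne (1,2-didehydro arene) | COC1=CC(O[Si](C(C)C)(C(C)C)C(C)C)=CC#C1 | intermediate
7 | [2-methoxy-6-methyl-4-[tri(propan-2-yl)silyloxy]phenyl]magnesium bromide | COc1cc(O[Si](C(C)C)(C(C)C)C(C)C)cc(C)c1[Mg]Br | intermediate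
8 | 2-methoxy-6-methyl-4-[tri(propan-2-yl)silyloxy]benzoic acid | COc1cc(O[Si](C(C)C)(C(C)C)C(C)C)cc(C)c1C(=O)O | intermediate
9 | benzyl 2-methoxy-6-methyl-4-[tri(propan-2-yl)silyloxy]benzoate | COc1cc(O[Si](C(C)C)(C(C)C)C(C)C)cc(C)c1C(=O)OCc1ccccc1 | intermediate
10 | benzyl 4-hydroxy-2-methoxy-6-methylbenzoate | COc1cc(O)cc(C)c1C(=O)OCc1ccccc1 | intermediate
11 | orsellinic acid (2,4-dihydroxy-6-methylbenzoic acid) | Cc1cc(O)cc(O)c1C(=O)O | starting material
12 | benzyl 2,4-bis(benzyloxy)-6-methylbenzoate | Cc1cc(OCc2ccccc2)cc(OCc2ccccc2)c1C(=O)OCc1ccccc1 | intermediate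
13 | 2,4-bis(benzyloxy)-6-methylbenzoic acid | Cc1cc(OCc2ccccc2)cc(OCc2ccccc2)c1C(=O)O | intermediate
14 | prop-2-enyl 2,4-dihydroxy-6-methylbenzoate | Cc1cc(O)cc(O)c1C(=O)OCC=C | intermediate
15 | 2,4-bis(benzyloxy)-6-methylbenzoyl chloride | Cc1cc(OCc2ccccc2)cc(OCc2ccccc2)c1C(=O)Cl | intermediate
16 | prop-2-enyl 4-[2,4-bis(benzyloxy)-6-methylbenzoyl]oxy-2-hydroxy-6-methylbenzoate | Cc1cc(OC(=O)c2c(C)cc(OCc3ccccc3)cc2OCc2ccccc2)cc(O)c1C(=O)OCC=C | intermediate
17 | prop-2-enyl 2-(benzyloxy)-4-[2,4-bis(benzyloxy)-6-methylbenzoyl]oxy-6-methylbenzoate | Cc1cc(OC(=O)c2c(C)cc(OCc3ccccc3)cc2OCc2ccccc2)cc(OCc2ccccc2)c1C(=O)OCC=C | intermediate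
18 | 2-(benzyloxy)-4-[2,4-bis(benzyloxy)-6-methylbenzoyl]oxy-6-methylbenzoic acid | Cc1cc(OC(=O)c2c(C)cc(OCc3ccccc3)cc2OCc2ccccc2)cc(OCc2ccccc2)c1C(=O)O | intermediate
19 | 2-(benzyloxy)-4-[2,4-bis(benzyloxy)-6-methylbenzoyl]oxy-6-methylbenzoyl chloride | Cc1cc(OC(=O)c2c(C)cc(OCc3ccccc3)cc2OCc2ccccc2)cc(OCc2ccccc2)c1C(=O)Cl | intermediate
20 | benzyl 4-[2-(benzyloxy)-4-[2,4-bis(benzyloxy)-6-methylbenzoyl]oxy-6-methylbenzoyl]oxy-2-methoxy-6-methylbenzoate | COc1cc(OC(=O)c2c(C)cc(OC(=O)c3c(C)cc(OCc4ccccc4)cc3OCc3ccccc3)cc2OCc2ccccc2)cc(C)c1C(=O)OCc1ccccc1 | intermediate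
21 | 4-[4-(2,4-dihydroxy-6-methylbenzoyl)oxy-2-hydroxy-6-methylbenzoyl]oxy-2-methoxy-6-methylbenzoic acid | COc1cc(OC(=O)c2c(C)cc(OC(=O)c3c(C)cc(O)cc3O)cc2O)cc(C)c1C(=O)O | target

## Step count and risk

Total: 12 steps. Longest linear sequence: 7 steps (11 through steps 5, 6, 8, 9, 10, 11 and 12). The ring C branch from 1 is 6 steps (steps 1 to 4, 11 and 12).

**Step 2 (key step).** Several processes could divert it:
- deprotonation beside the silyloxy group, which would lead through the other aryne to the regioisomeric acid;
- capture of the aryne by 5 or by residual butyl-lithium instead of by the modestly nucleophilic methyl Grignard;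
- addition of methyl in the reverse sense;
- protonation of 7 before CO2 arrives.

Fallback: the ring C pattern is built by classical differentiation, setting out from 11. Carboxylate benzylation (BnBr, KHCO3, DMF) gives benzyl 2,4-dihydroxy-6-methylbenzoate F1. Silylation of the non-chelated O-4 (i-Pr3SiCl, imidazole) gives benzyl 2-hydroxy-6-methyl-4-[tri(propan-2-yl)silyloxy]benzoate F2. Methylation of the chelated O-2 (MeI, K2CO3, acetone) returns to the route at 9.

**Step 9.** Under carbonate in DMF the ring B phenoxide may transfer or lose the ring A acyl group (transesterification), or alkylation of the chelated phenol may be sluggish. Fallback: the benzyl ether is put on ring B before the ester bond exists, setting out from 14. Silylation at O-4 gives prop-2-enyl 2-hydroxy-6-methyl-4-[tri(propan-2-yl)silyloxy]benzoate F3. Mitsunobu etherification (BnOH, PPh3, diisopropyl azodicarboxylate) gives prop-2-enyl 2-(benzyloxy)-6-methyl-4-[tri(propan-2-yl)silyloxy]benzoate F4. Bu4NF/AcOH gives prop-2-enyl 2-(benzyloxy)-4-hydroxy-6-methylbenzoate F5, and acylation with 15 (made from 13 as in step 8; Et3N, DMAP) returns to the route at 17.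

**Step 11.** The HCl set free during acid chloride formation may cleave the benzyl ether ortho to the acyl chloride, and attack of the phenol on an acyl carbon flanked by two ortho substituents may be so slow that hydrolysis on work-up wins. Fallback: ring B is carried with its O-2 free and the acid is activated as a mixed trifluoroacetic anhydride, setting out from 16. Deallylation as in step 10 gives 4-[2,4-bis(benzyloxy)-6-methylbenzoyl]oxy-2-hydroxy-6-methylbenzoic acid F6. Condensation with 10 by trifluoroacetic anhydride in toluene, a method suited to hindered ortho-hydroxy benzoic acids, gives benzyl 4-[4-[2,4-bis(benzyloxy)-6-methylbenzoyl]oxy-2-hydroxy-6-methylbenzoyl]oxy-2-methoxy-6-methylbenzoate F7 (the same structure as A1). Hydrogenolysis as in step 12 returns to the route at 21.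

**Step 6.** Hydroxide attack on the shielded ester carbonyl may be slow, and forcing conditions invite decarboxylation on acidification. Fallback: the ester is cleaved at the alkyl side instead, setting out from 14. Benzylation of both phenols (BnBr, K2CO3, DMF) gives prop-2-enyl 2,4-bis(benzyloxy)-6-methylbenzoate F8, and deallylation with Pd(PPh3)4 and N-methylaniline returns to the route at 13.

## Further compounds

F1 | step 2 | benzyl 2,4-dihydroxy-6-methylbenzoate | Cc1cc(O)cc(O)c1C(=O)OCc1ccccc1
F2 | step 2 | benzyl 2-hydroxy-6-methyl-4-[tri(propan-2-yl)silyloxy]benzoate | Cc1cc(O[Si](C(C)C)(C(C)C)C(C)C)cc(O)c1C(=O)OCc1ccccc1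
F3 | step 9 | prop-2-enyl 2-hydroxy-6-methyl-4-[tri(propan-2-yl)silyloxy]benzoate | Cc1cc(O[Si](C(C)C)(C(C)C)C(C)C)cc(O)c1C(=O)OCC=C
F4 | step 9 | prop-2-enyl 2-(benzyloxy)-6-methyl-4-[tri(propan-2-yl)silyloxy]benzoate | Cc1cc(O[Si](C(C)C)(C(C)C)C(C)C)cc(OCc2ccccc2)c1C(=O)OCC=C
F5 | step 9 | prop-2-enyl 2-(benzyloxy)-4-hydroxy-6-methylbenzoate | Cc1cc(O)cc(OCc2ccccc2)c1C(=O)OCC=C
F6 | step 11 | 4-[2,4-bis(benzyloxy)-6-methylbenzoyl]oxy-2-hydroxy-6-methylbenzoic acid | Cc1cc(OC(=O)c2c(C)cc(OCc3ccccc3)cc2OCc2ccccc2)cc(O)c1C(=O)O
F7 | step 11 | benzyl 4-[4-[2,4-bis(benzyloxy)-6-methylbenzoyl]oxy-2-hydroxy-6-methylbenzoyl]oxy-2-methoxy-6-methylbenzoate | COc1cc(OC(=O)c2c(C)cc(OC(=O)c3c(C)cc(OCc4ccccc4)cc3OCc3ccccc3)cc2O)cc(C)c1C(=O)OCc1ccccc1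
F8 | step 6 | prop-2-enyl 2,4-bis(benzyloxy)-6-methylbenzoate | Cc1cc(OCc2ccccc2)cc(OCc2ccccc2)c1C(=O)OCC=C
A1 | alternative 1 | benzyl 4-[4-[2,4-bis(benzyloxy)-6-methylbenzoyl]oxy-2-hydroxy-6-methylbenzoyl]oxy-2-methoxy-6-methylbenzoate | COc1cc(OC(=O)c2c(C)cc(OC(=O)c3c(C)cc(OCc4ccccc4)cc3OCc3ccccc3)cc2O)cc(C)c1C(=O)OCc1ccccc1
A2 | alternative 1 | 4-methoxy-4-(trimethylsilyloxy)buta-1,3-dien-2-yl 2,4-bis(benzyloxy)-6-methylbenzoate (ketene acetal geometry not defined) | C=C(OC(=O)c1c(C)cc(OCc2ccccc2)cc1OCc1ccccc1)C=C(OC)O[Si](C)(C)C
A3 | alternative 1 | benzyl 4-(but-2-ynoyloxy)-2-methoxy-6-methylbenzoate | CC#CC(=O)Oc1cc(C)c(C(=O)OCc2ccccc2)c(OC)c1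
A4 | alternative 2 | benzyl 4-[2-(benzyloxy)-4-(2,4-dihydroxy-6-methylbenzoyl)oxy-6-methylbenzoyl]oxy-2-methoxy-6-methylbenzoate | COc1cc(OC(=O)c2c(C)cc(OC(=O)c3c(C)cc(O)cc3O)cc2OCc2ccccc2)cc(C)c1C(=O)OCc1ccccc1
A5 | alternative 2 | 6-(2,4-dioxopentyl)-2,2-dimethyl-1,3-dioxin-4-one | CC(=O)CC(=O)CC1=CC(=O)OC(C)(C)O1
A6 | alternative 2 | benzyl 4-[2-(benzyloxy)-4-hydroxy-6-methylbenzoyl]oxy-2-methoxy-6-methylbenzoate | COc1cc(OC(=O)c2c(C)cc(O)cc2OCc2ccccc2)cc(C)c1C(=O)OCc1ccccc1
A7 | alternative 2 | 3-(benzyloxy)-4-[(4-benzyloxycarbonyl-3-methoxy-5-methylphenoxy)carbonyl]-5-methylphenyl 3,5,7-trioxooctanoate | CC(=O)CC(=O)CC(=O)CC(=O)Oc1cc(C)c(C(=O)Oc2cc(C)c(C(=O)OCc3ccccc3)c(OC)c2)c(OCc2ccccc2)c1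
A8 | alternative 3 | benzyl 4-[2-(benzyloxy)-4-[2-hydroxy-6-methyl-4-[tri(propan-2-yl)silyloxy]benzoyl]oxy-6-methylbenzoyl]oxy-2-methoxy-6-methylbenzoate | COc1cc(OC(=O)c2c(C)cc(OC(=O)c3c(C)cc(O[Si](C(C)C)(C(C)C)C(C)C)cc3O)cc2OCc2ccccc2)cc(C)c1C(=O)OCc1ccccc1
A9 | alternative 3 | ethynyloxytri(propan-2-yl)silane | C#CO[Si](C(C)C)(C(C)C)C(C)C
A10 | alternative 3 | 3-(benzyloxy)-4-[(4-benzyloxycarbonyl-3-methoxy-5-methylphenoxy)carbonyl]-5-methylphenyl (E)-5-diazo-3-methyl-4-oxopent-2-enoate | [N-]=[N+]=CC(=O)/C(C)=C/C(=O)Oc1cc(C)c(C(=O)Oc2cc(C)c(C(=O)OCc3ccccc3)c(OC)c2)c(OCc2ccccc2)c1
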